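**Plan**

1. Cuts: first the C13–C14 bond (C1 = lactone carbonyl carbon, C26 = OCH2), taken as the central bond of a temporary diyne C12≡C13–C14≡C15; then the ester bond C1–O.
2. Enabling feature: the 27-membered ring (C1–C26 plus the ring oxygen) is an unbranched, unsubstituted polymethylene loop. Its C13–C14 bond is the chain midpoint, 13 carbons from C1 and 13 from C26, so both arms are the same C13 ω-alkyne and the ring can close there, far from the ester.
3. Forward: 11-bromoundecan-1-ol plus acetylide gives tridec-12-yn-1-ol; part of it is oxidised to tridec-12-ynoic acid; esterification joins the two arms; oxidative alkyne coupling closes the single ring; hydrogenation removes the two helper triple bonds.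
4. Stereochemistry: the target has no stereocentre and no C=C, so nothing has to be set; the alkyne level avoids E/Z mixtures and chain-length scrambling before saturation.

Key step: step 4

Remark: 11-bromoundecan-1-ol and the lithium acetylide–ethylenediamine complex are taken as purchased materials.

**Route**

Step 1
Reactants: 1 11-bromoundecan-1-ol
Product: 4 tridec-12-yn-1-ol, via lithium 11-bromoundecan-1-olate 2 (not isolated), via lithium tridec-12-yn-1-olate 3 (not isolated)
Conditions: LiC≡CH·H2NCH2CH2NH2 (3 equiv), DMSO, 10 °C → rt; then H2O
Reagents that add atoms: lithium acetylide–ethylenediamine complex, [Li]C#C.NCCN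
Why: Acetylide alkylation (SN2): the first equivalent of acetylide deprotonates the hydroxyl to alkoxide 2, a second displaces the unhindered primary bromide in DMSO to give alkoxide 3, and water releases 4; no stereocentre is formed.

Step 2
Reactants: 4 tridec-12-yn-1-ol
Product: 6 tridec-12-ynoic acid, via tridec-12-ynal 5 (not isolated)
Conditions: CrO3, H2SO4, H2O, acetone, 0 °C → rt
Reagents that add atoms: water, O
Why: Jones oxidation of about half of the batch of 4 should proceed through the chromate ester to aldehyde 5, whose hydrate is oxidised on to the acid, a terminal alkyne being tolerated by this reagent.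

Step 3
Reactants: 4 tridec-12-yn-1-ol; 6 tridec-12-ynoic acid
Product: 7 tridec-12-yn-1-yl tridec-12-ynoate
Conditions: TsOH·H2O (5 mol%), toluene, reflux, Dean–Stark trap
Reagents that add atoms: none
Why: Fischer esterification of equimolar primary alcohol and unhindered acid, driven to completion by azeotropic removal of water, should leave both terminal alkynes untouched.

Step 4
Reactants: 7 tridec-12-yn-1-yl tridec-12-ynoate
Product: 8 1-oxacycloheptacosa-13,15-diyn-2-one (hexacosa-12,14-diyn-26-olide)
Conditions: Cu(OAc)2·H2O (10 equiv), pyridine/Et2O 3:1, 35–40 °C, 7 added by syringe pump over 12 h, final concentration ca. 1 mM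
Reagents that add atoms: none
Why: Each terminal C–H (at C13 and at C14) is π-activated by copper and deprotonated by pyridine/acetate to a copper acetylide; the two acetylide carbons meet on a dinuclear copper core and are joined while two Cu(OAc)2 are reduced to monovalent copper, which forms the sp–sp bond C13–C14. The closest known reaction type is the Eglinton variant of the Glaser coupling run under high dilution, the classical entry to macrocyclic 1,3-diynes including diyne lactones. The 27-membered ring is closed end to end by head-to-head union of the two alkyne termini of one chain, so that both triple bonds (C12≡C13 and C14≡C15) become endocyclic, and a ring of this size accommodates the linear six-carbon rod C11–C16 without strain. No stereocentre and no double bond is created, so no stereocontrol is required. The selectivity needed is ring closure over intermolecular coupling (linear oligomers and the 54-membered cyclic dimer); it is secured by slow addition of 7 into a large excess of Cu(OAc)2, which keeps the stationary concentration of free alkyne low, while the two alkyne C–H bonds are the only reactive sites and the ester, at least ten CH2 groups away from either alkyne, is inert to pyridine and Cu(OAc)2. Because alkynes do not migrate under these conditions, the chain length of 26 carbons should be fixed exactly.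

Step 5
Reactants: 8 1-oxacycloheptacosa-13,15-diyn-2-one
Product: 9 26-hexacosanolide (1-oxacycloheptacosan-2-one)
Conditions: H2 (1 atm), Pd/C (10 wt% Pd), EtOAc, rt
Reagents that add atoms: none
Why: Heterogeneous catalytic hydrogenation should take up four equivalents of H2 and saturate both triple bonds, while the lactone C–O bond at C26 is neither allylic, propargylic nor benzylic and so is not cleaved; no stereocentre arises.

**Compound list**

1 | 11-bromoundecan-1-ol | OCCCCCCCCCCCBr | starting material
2 | lithium 11-bromoundecan-1-olate | [Li]OCCCCCCCCCCCBr | intermediate (not isolated)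
3 | lithium tridec-12-yn-1-olate | [Li]OCCCCCCCCCCCC#C | intermediate (not isolated)
4 | tridec-12-yn-1-ol | C#CCCCCCCCCCCCO | intermediate
5 | tridec-12-ynal | C#CCCCCCCCCCCC=O | intermediate (not isolated)
6 | tridec-12-ynoic acid | C#CCCCCCCCCCCC(=O)O | intermediate
7 | tridec-12-yn-1-yl tridec-12-ynoate | C#CCCCCCCCCCCC(=O)OCCCCCCCCCCCC#C | intermediate
8 | 1-oxacycloheptacosa-13,15-diyn-2-one (hexacosa-12,14-diyn-26-olide) | O=C1CCCCCCCCCCC#CC#CCCCCCCCCCCCO1 | intermediate
9 | 26-hexacosanolide (1-oxacycloheptacosan-2-one) | O=C1CCCCCCCCCCCCCCCCCCCCCCCCCO1 | target

**Summary**

Total step count: 5. Longest linear sequence: 5 steps (1 → 4 → 6 → 7 → 8 → 9).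

**Steps most likely to fail**

Step 4 (ring closure). The risk is that intermolecular alkyne coupling outruns ring closure, so that linear oligomers and the 54-membered cyclic dimer form even under slow addition. The fallback sets out from 4 and 6, forms the C13–C14 bond intermolecularly and moves the ring closure to the ester bond. Alkynol 4 is brominated at the alkyne terminus (NBS, AgNO3 cat., acetone) to 13-bromotridec-12-yn-1-ol F1. This is joined to acid 6 by Cadiot–Chodkiewicz coupling (CuCl cat., NH2OH·HCl, EtNH2, MeOH/H2O) to give 26-hydroxyhexacosa-12,14-diynoic acid F2. Hydrogenation (H2, Pd/C, THF) should give 26-hydroxyhexacosanoic acid F3. This is activated with 2,4,6-trichlorobenzoyl chloride and Et3N in THF as the mixed anhydride 26-hydroxyhexacosanoic 2,4,6-trichlorobenzoic anhydride F4 and lactonised under Yamaguchi conditions (slow addition to DMAP in refluxing toluene). The fallback comes back to the route at target 9.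

Step 1 (acetylide alkylation with a free hydroxyl). The risk is that the bromo alkoxide formed first undergoes intermolecular ether formation or stays out of solution, so that displacement by acetylide is incomplete. The fallback sets out from 1 and masks the hydroxyl. Compound 1 is converted with 3,4-dihydro-2H-pyran and pyridinium p-toluenesulfonate in CH2Cl2 into racemic 2-[(11-bromoundecyl)oxy]oxane F5. This is alkylated with LiC≡CH·H2NCH2CH2NH2 in DMSO to 2-(tridec-12-yn-1-yloxy)oxane F6. The acetal is then cleaved with TsOH·H2O in MeOH, and the fallback comes back to the route at 4.

Step 2 (oxidation in the presence of the alkyne). The risk is attack of the acidic hexavalent chromium medium on the terminal alkyne (hydration or oxidative degradation) during the slow second oxidation stage of a lipophilic substrate. The fallback sets out from 1 and reverses the order of events, so that the oxidant never meets the alkyne. Compound 1 is oxidised (CrO3, H2SO4, acetone) to 11-bromoundecanoic acid F7. This is alkylated as its carboxylate with LiC≡CH·H2NCH2CH2NH2 (3 equiv) in DMSO, followed by acidic work-up, and the fallback comes back to the route at 6.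

**Further compounds**

F1 | step 4 | 13-bromotridec-12-yn-1-ol | OCCCCCCCCCCCC#CBr
F2 | step 4 | 26-hydroxyhexacosa-12,14-diynoic acid | OCCCCCCCCCCCC#CC#CCCCCCCCCCCC(=O)O
F3 | step 4 | 26-hydroxyhexacosanoic acid | OCCCCCCCCCCCCCCCCCCCCCCCCCC(=O)O
F4 | step 4 | 26-hydroxyhexacosanoic 2,4,6-trichlorobenzoic anhydride | OCCCCCCCCCCCCCCCCCCCCCCCCCC(=O)OC(=O)c1c(Cl)cc(Cl)cc1Cl
F5 | step 1 | 2-[(11-bromoundecyl)oxy]oxane (racemic) | BrCCCCCCCCCCCOC1CCCCO1
F6 | step 1 | 2-(tridec-12-yn-1-yloxy)oxane (racemic) | C#CCCCCCCCCCCCOC1CCCCO1
F7 | step 2 | 11-bromoundecanoic acid | OC(=O)CCCCCCCCCCBr
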